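Remark on the chemistry: the target is achiral and is drawn as one of its equivalent enol tautomers. The labels C1–C8a are those of one naphthalen-1(4H)-one half of the target (C1 carbonyl carbon, C2 bridge-bearing carbon, C3 enol carbon, C4 quaternary carbon, ring A = C4a–C8a with the acetyl group on C7) and are kept for every intermediate, whatever its systematic name.

## Structural features

The target consists of two identical 7-acetyl-3,6,8-trihydroxy-4,4-dimethylnaphthalen-1(4H)-one units joined by a single methylene carbon between their C2 atoms. In each unit, ring A is aromatic and carries hydroxyl groups at C6 and C8, the acetyl group between them at C7, and one hydrogen at C5. Ring B is a cyclic 1,3-dione held as its enol, with the C1 carbonyl peri to the C8 hydroxyl, the enol oxygen on C3, and C4 as a benzylic quaternary carbon with two methyl groups. There is no stereocentre, so no relative or absolute configuration has to be set. The fragile parts are the 1,5-bis(enol) array around the bridge, which can lose water to a pyran or fragment by retro-Michael reaction, and the acidic, metal-binding enols and chelated phenols. The real difficulties are the quaternary C4 wedged between C4a and the C3 carbonyl, and placing the acetyl group on C7 while C2 (the most nucleophilic carbon of a free 1,3-dione) and C5 stay untouched. The key step uses the fact that C4 is both alpha to the C3 carbonyl and bonded to the aromatic carbon C4a, so arylation of an isopropyl ketone enolate forms C4–C4a, creates the quaternary carbon and closes ring B at once.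

## Logic of the disconnections

**14 to two molecules of 12.** Both C2–CH2 bonds are cut. The bridge is a 1,5-relationship between two enolised 1,3-diones, the retron of a Knoevenagel condensation followed by a Michael addition with a one-carbon aldehyde. Because the halves are identical, one monomer serves twice and the problem is halved. The forward step must be the last one and must be mild, since acid or dehydrating conditions would close the bis-enol to a pyran; the acetyl groups therefore have to be in place already.

**12 to 11.** The three O–CH3 bonds (C1 enol ether, C6 and C8 aryl ethers) are cut. All acidic, chelating hydroxyl groups then appear in one late operation, and every earlier intermediate is neutral and easy to handle. The forward step needs a reagent that cleaves aryl methyl ethers and the vinylogous ester without harming the aryl ketone.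

**11 to 10.** The C7–acetyl bond is cut. The acetyl group is introduced while the dione is still masked, because a free cyclic 1,3-dione would be acylated at C2 in preference to ring A. In 10, C2 belongs to an electron-poor vinylogous ester, C7 lies between two methoxy donors, and C5 is shielded by the methyl groups on C4. The gain is an arene without a second enolisable ketone for the ring closure. The demand is regioselective acylation at C7 without loss of the enol ether.

**10 to 9.** The C4–C4a bond is cut. This opens ring B and turns the quaternary carbon into an isopropyl group next to a ketone, with an aryl bromide as the partner. The forward step must arylate the enolate at carbon, needs the aryl ring and the acyl group cis on the enol ether double bond, and must have no other acidic site.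

**9 to 8.** The C1–OCH3 bond is cut. Conjugate addition of the alcohol to an ynone places the oxygen on the aryl-bearing carbon without ambiguity, which O-alkylation of the corresponding 1,3-diketone would not do. The forward step has to deliver the E isomer.

**8 to 5 and 6.** The bond between the alkyne carbon and the carbonyl carbon is cut, giving an arylacetylene and an isobutyryl donor. The forward step must metalate the alkyne without touching the aryl bromide, which rules out alkyllithium bases, and must stop at the ketone, which calls for an acyl donor that transfers only once.

**5 to 3 and 4.** The triple bond is cut back to an aldehyde plus a one-carbon diazophosphonate. This is a mild homologation that tolerates the aryl bromide.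

**3 to 1.** The aryl–CHO bond is cut. The forward formylation must go ortho to bromine, at the position that is ortho to one methoxy group and para to the other.

## Other disconnections considered

**Alternative 1:** Both C1–C8a bonds are cut, leaving the bridge and both quaternary carbons in the acyclic bis(β-keto ester) dimethyl 2,4-bis[2-(4-acetyl-3,5-dimethoxyphenyl)-2-methylpropanoyl]pentanedioate A1. The forward key step would be a double intramolecular Friedel–Crafts acylation in a dehydrating sulfonic acid medium, each ester carbonyl attacking the arene position ortho to the quaternary carbon. It would give the tetramethyl ether of the target, A2, which needs only ether cleavage.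
- In its favour: both rings B close in one operation, and the arene is symmetric about the quaternary substituent, so the closure has no regiochemical question. The bridge and both acetyl groups are already present, so the late C7 acetylation and the final coupling of the chosen plan are avoided; on these two points it is the better plan. The quaternary carbon comes from simple enolate methylation without palladium, which is at least equal.
- Against it: an ester is a weak acylating agent, and it must attack a position between a methoxy group and the quaternary carbon on a ring that carries an acetyl group. The hot acid required would expose A1 to ester hydrolysis with decarboxylation, to retro-Claisen cleavage of the hindered ketones and to dehydration of the 1,5-dicarbonyl array to a pyran. Two closures must both succeed in one molecule.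
- Comparison: structurally it is more convergent. Mechanistically it relies on a forcing electrophilic closure, where the chosen plan uses a catalytic enolate arylation under basic conditions that suit the masked dione. Step economy is comparable, because A1 needs two crossed Claisen condensations with a hindered acyl unit.

**Alternative 2:** Ring A is dismantled at C4a–C5, C5–C6, C7–C8 and C8–C8a. Ring B with its quaternary carbon exists first as the dienone diazoketone 3-(2-diazoacetyl)-5-methoxy-4,4-dimethylcyclohexa-2,5-dien-1-one A3, and C6 and C7 come from the siloxyalkyne triisopropyl{[(2-methyl-1,3-dioxolan-2-yl)ethynyl]oxy}silane A4. The forward key step would be a blue-light Wolff rearrangement of A3, then [2+2] addition of A4, four-electron ring opening, six-electron ring closure and tautomerisation. It would give the phenol 8-hydroxy-3-methoxy-4,4-dimethyl-7-(2-methyl-1,3-dioxolan-2-yl)-6-(triisopropylsilyloxy)naphthalen-1(4H)-one A5.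
- In its favour: ring A appears fully substituted, with the acetyl group already on C7 as its ketal and the two oxygens differentiated. No electrophilic substitution with a regiochemical risk is needed, and on this point it is better than the chosen plan. Four bonds form in one metal-free cascade, which is also better in bond count for the key step.
- Against it: A3 is a 4,4-disubstituted cyclohexa-2,5-dienone, a chromophore with photochemistry of its own, so selective excitation of the diazo group is critical. The reacting terminus sits next to the quaternary carbon, which should slow the closure. A3 and A4 each need a multistep preparation, A4 is a labile ynol ether, and the quaternary carbon still has to be made inside A3.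
- Comparison: the end game (unmasking, then the one-carbon coupling) is equal to that of the chosen plan. Overall the route is expected to be longer and to rest on less available materials.

**Alternative 3:** C1–C2 and C3–C4 are cut, giving 3,5-dimethoxy-8,8-dimethylbicyclo[4.2.0]octa-1,3,5-trien-7-one A6 and ethoxyethyne A7. The forward key step would be thermal four-electron opening of A6 and [4+2] capture of the opened form by A7, the alkyne carbon bearing hydrogen bonding to the ketene carbon and the ethoxy-bearing carbon to the CMe2 terminus. It would give 3-ethoxy-6,8-dimethoxy-4,4-dimethylnaphthalen-1(4H)-one A8.
- In its favour: it is thermal, needs no metal or base, joins two fragments, and delivers the dione masked as a vinylogous ester. In protecting C2 it is the equal of the chosen plan.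
- Against it: the CMe2 terminus of the opened form carries methyl hydrogens well placed for a 1,5-hydrogen shift to the ketene carbon, which would compete with the cycloaddition. The terminus is fully substituted and therefore slow to react. A6 is not a simple compound to prepare regioselectively, and A7 is volatile and unstable.
- Comparison: A8 lacks the acetyl group, so the C7 acylation and the rest of the end game are the same as in the chosen plan, with no gain there. Step economy is equal at best, and the key step is mechanistically less secure than an enolate arylation at the only acidic site.

Key step: step 5

## Route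

Step 1
Reactants: 1 1-bromo-3,5-dimethoxybenzene
Product: 3 2-bromo-4,6-dimethoxybenzaldehyde, via iminium chloride 2 (not isolated)
Conditions: POCl3, DMF, 0 → 90 °C; then H2O
Reagents that add atoms: N,N-dimethylformamide, CN(C)C=O; water, O
Why: Vilsmeier–Haack formylation: the chloroiminium ion from DMF and POCl3 should attack the position flanked by bromine and one methoxy group, which is ortho to one methoxy donor, para to the other and less crowded than the position between the two methoxy groups; hydrolysis of iminium chloride 2 on work-up releases the aldehyde.

Step 2
Reactants: 3 2-bromo-4,6-dimethoxybenzaldehyde; 4 dimethyl (1-diazo-2-oxopropyl)phosphonate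
Product: 5 1-bromo-2-ethynyl-3,5-dimethoxybenzene
Conditions: K2CO3, MeOH, rt
Reagents that add atoms: none
Why: Seyferth–Gilbert homologation with the Ohira–Bestmann reagent: methanolysis of 4 gives the diazomethylphosphonate anion, which adds to the aldehyde, loses dimethyl phosphate and N2 and rearranges by 1,2-hydride shift to the terminal alkyne; the carbonate conditions leave the aryl bromide and the ethers untouched.

Step 3
Reactants: 5 1-bromo-2-ethynyl-3,5-dimethoxybenzene; 6 N-methoxy-N,2-dimethylpropanamide
Product: 8 1-(2-bromo-4,6-dimethoxyphenyl)-4-methylpent-1-yn-3-one, via lithium acetylide 7 (not isolated)
Conditions: LiN(SiMe3)2, THF, −78 °C; then 6, −78 → 0 °C; then cold 1 M aq. HCl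
Reagents that add atoms: none
Why: Acylation of an alkynyllithium with an N-methoxy-N-methyl amide: the silylamide base removes the acetylenic proton without bromine–lithium exchange, the amide transfers its acyl group only once so the reaction stops at the ynone, and the cold acid quench protonates the liberated amine before it can add to the ynone.

Step 4
Reactants: 8 1-(2-bromo-4,6-dimethoxyphenyl)-4-methylpent-1-yn-3-one
Product: 9 (E)-1-(2-bromo-4,6-dimethoxyphenyl)-1-methoxy-4-methylpent-1-en-3-one
Conditions: NaOMe (0.2 equiv), MeOH, 0 °C → rt
Reagents that add atoms: methanol, CO
Why: Base-catalysed oxa-Michael addition to the ynone: methoxide adds to the aryl-bearing carbon and the allenolate should be protonated on the side of the small methoxy group, away from the di-ortho-substituted aryl ring, which places the aryl ring cis to the acyl group (E); under the reversible alkoxide conditions this is also expected to be the more stable isomer.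

Step 5
Reactants: 9 (E)-1-(2-bromo-4,6-dimethoxyphenyl)-1-methoxy-4-methylpent-1-en-3-one
Product: 10 4,5,7-trimethoxy-1,1-dimethylnaphthalen-2(1H)-one
Conditions: Pd2(dba)3 (2.5 mol %), P(tBu)3 (6 mol %), NaOtBu (1.5 equiv), toluene, 80 °C
Reagents that add atoms: none
Why: Zerovalent palladium bearing P(tBu)3 should insert into the C4a–Br bond, which is not deactivated because both methoxy groups are meta to bromine, while NaOtBu removes the only acidic proton, the isopropyl C–H next to the C3 carbonyl, to give a cross-conjugated sodium dienolate. Exchange of bromide for the enolate gives a seven-membered arylpalladium enolate chelate, and C–C reductive elimination forms C4–C4a and closes ring B as a six-membered carbocycle in which both enolate carbons lie inside the new ring. The closest known reaction type is the palladium-catalysed intramolecular alpha-arylation of ketone enolates, including the alpha'-arylation of vinylogous esters with formation of benzylic quaternary carbons. No stereocentre arises, because C4 carries two identical methyl groups. The step needs C-arylation and not O-arylation, although both would give six-membered rings; the bulky, electron-rich phosphine favours C–C reductive elimination and the C-arylated ketone is the more stable product. It also needs the aryl ring cis to the acyl group, which the E enol ether provides, and any Z isomer can equilibrate under the alkoxide conditions by addition–elimination at C1. Selectivity for C4 is secured by the methyl enol ether at C1, which leaves C2 without an acidic hydrogen and prevents an unreactive palladium diketonate, and the product has no enolisable hydrogen, so a second arylation cannot follow.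

Step 6
Reactants: 10 4,5,7-trimethoxy-1,1-dimethylnaphthalen-2(1H)-one
Product: 11 6-acetyl-4,5,7-trimethoxy-1,1-dimethylnaphthalen-2(1H)-one (acetyl on C7 of the target numbering)
Conditions: AcCl (1.3 equiv), SnCl4 (2.5 equiv), CH2Cl2, −20 → 0 °C
Reagents that add atoms: acetyl chloride, CC(Cl)=O
Why: Friedel–Crafts acylation: SnCl4 binds the C3 carbonyl and so switches off the enol-ether nucleophilicity of C2, while ring A keeps two methoxy donors; C7 is ortho to both of them and para to C4a, whereas C5 is shielded by the two methyl groups on the peri carbon C4, so the acetyl group should enter at C7.

Step 7
Reactants: 11 6-acetyl-4,5,7-trimethoxy-1,1-dimethylnaphthalen-2(1H)-one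
Product: 12 7-acetyl-3,6,8-trihydroxy-4,4-dimethylnaphthalen-1(4H)-one
Conditions: BBr3 (6 equiv), CH2Cl2, −78 °C → rt; then H2O
Reagents that add atoms: none
Why: Lewis-acid cleavage of methyl ethers: BBr3 coordinates each oxygen and bromide removes the methyl group by SN2 displacement, which cleaves the two aryl ethers (both activated by the ortho acetyl group) and the vinylogous ester at C1 alike; hydrolysis of the boron esters on work-up gives the triol, whose unmasked 1,3-dione settles as the C3 enol with the C1 carbonyl hydrogen-bonded to the C8 hydroxyl.

Step 8
Reactants: 12 7-acetyl-3,6,8-trihydroxy-4,4-dimethylnaphthalen-1(4H)-one (two equivalents)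
Product: 14 2,2'-methylenebis[7-acetyl-3,6,8-trihydroxy-4,4-dimethylnaphthalen-1(4H)-one] (target CNP0295164.0), via methylidene trione 13 (not isolated)
Conditions: 37 % aq. CH2O (0.5 equiv), EtOH, rt
Reagents that add atoms: formaldehyde, C=O
Why: Knoevenagel condensation followed by Michael addition: C2 of the enolised 1,3-dione is the most nucleophilic carbon of 12 and condenses with formaldehyde to the methylidene trione 13, which is trapped at once by a second molecule of 12, as in the formation of methylenebis(1,3-diones); with half an equivalent of formaldehyde under neutral, mild conditions the bis-enol should neither dehydrate to a pyran nor react at the hindered, deactivated C5.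

## Compound list

1 | 1-bromo-3,5-dimethoxybenzene | COc1cc(Br)cc(OC)c1 | starting material
2 | [(2-bromo-4,6-dimethoxyphenyl)methylidene]dimethylammonium chloride (iminium chloride, not isolated) | C[N+](C)=Cc1c(Br)cc(OC)cc1OC.[Cl-] | intermediate
3 | 2-bromo-4,6-dimethoxybenzaldehyde | COc1cc(Br)c(C=O)c(OC)c1 | intermediate
4 | dimethyl (1-diazo-2-oxopropyl)phosphonate | COP(=O)(OC)C(=[N+]=[N-])C(C)=O | starting material
5 | 1-bromo-2-ethynyl-3,5-dimethoxybenzene | COc1cc(Br)c(C#C)c(OC)c1 | intermediate
6 | N-methoxy-N,2-dimethylpropanamide | CC(C)C(=O)N(C)OC | starting material
7 | lithium (2-bromo-4,6-dimethoxyphenyl)acetylide (not isolated) | [Li]C#Cc1c(Br)cc(OC)cc1OC | intermediate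
8 | 1-(2-bromo-4,6-dimethoxyphenyl)-4-methylpent-1-yn-3-one | CC(C)C(=O)C#Cc1c(Br)cc(OC)cc1OC | intermediate
9 | (E)-1-(2-bromo-4,6-dimethoxyphenyl)-1-methoxy-4-methylpent-1-en-3-one | CO/C(=C/C(=O)C(C)C)c1c(Br)cc(OC)cc1OC | intermediate
10 | 4,5,7-trimethoxy-1,1-dimethylnaphthalen-2(1H)-one | COC1=CC(=O)C(C)(C)c2cc(OC)cc(OC)c21 | intermediate
11 | 6-acetyl-4,5,7-trimethoxy-1,1-dimethylnaphthalen-2(1H)-one | COC1=CC(=O)C(C)(C)c2cc(OC)c(C(C)=O)c(OC)c21 | intermediate
12 | 7-acetyl-3,6,8-trihydroxy-4,4-dimethylnaphthalen-1(4H)-one | CC(=O)c1c(O)cc2c(c1O)C(=O)C=C(O)C2(C)C | intermediate
13 | 7-acetyl-6,8-dihydroxy-4,4-dimethyl-2-methylidenenaphthalene-1,3(2H,4H)-dione (not isolated) | CC(=O)c1c(O)cc2c(c1O)C(=O)C(=C)C(=O)C2(C)C | intermediate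
14 | 2,2'-methylenebis[7-acetyl-3,6,8-trihydroxy-4,4-dimethylnaphthalen-1(4H)-one] | CC(=O)c1c(O)cc2c(c1O)C(=O)C(CC1=C(O)C(C)(C)c3cc(O)c(C(C)=O)c(O)c3C1=O)=C(O)C2(C)C | target

## Step count and least certain steps

Total: 8 steps. Longest linear sequence: 8 steps (1 to 14); the last step uses two molecules of the same monomer, so there is no separate branch.

**Step 5 (key step).** The most likely failures are reductive loss of bromine if enolisation of the hindered isopropyl C–H is slow compared with decay of the arylpalladium bromide, ring closure through oxygen instead of carbon, and exchange of the enol ether by tert-butoxide. Fallback: from 9, a photostimulated radical-chain substitution (SRN1; KOtBu, DMSO, irradiation at rt). The enolate passes an electron to the aryl bromide, bromide leaves, and the aryl radical is captured by the enolate carbon. This forms the same C4–C4a bond without palladium and returns to the route at 10; no new compound is made on the way.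

**Step 6.** The most likely failures are slow acylation, because SnCl4 is bound by the vinylogous ester and the site lies between two methoxy groups, with competing attack at C5, and loss of the enol ether followed by acylation at C2. Fallback: from 10, the C3 ketone is reduced with iBu2AlH (THF, −78 °C, basic work-up) to the racemic allylic alcohol 4,5,7-trimethoxy-1,1-dimethyl-1,2-dihydronaphthalen-2-ol F1. Its alkoxide is then lithiated between the two methoxy groups (n-BuLi, TMEDA, THF, 0 °C) and the aryllithium is quenched with N-methoxy-N-methylacetamide to give racemic 1-(6-hydroxy-1,3,8-trimethoxy-5,5-dimethyl-5,6-dihydronaphthalen-2-yl)ethan-1-one F2. Oxidation of the allylic alcohol with MnO2 (CH2Cl2, rt) returns to the route at 11. Directed metalation fixes the position of the acetyl group independently of electrophilic reactivity.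

**Step 8.** The most likely failures are over-condensation (loss of water from the bis-enol to a pyran, or uptake of further one-carbon units on ring A or as oligomers) and an incomplete Michael step. Fallback: from 12, one portion is aminomethylated at C2 with dimethyl(methylidene)ammonium iodide (CH2Cl2, rt) to the Mannich base 7-acetyl-2-[(dimethylamino)methyl]-3,6,8-trihydroxy-4,4-dimethylnaphthalen-1(4H)-one F3. F3 is then heated with one equivalent of 12 (dioxane, 80 °C), so that loss of dimethylamine releases the Michael acceptor only in the presence of its partner. This returns to the route at 14.

**Step 3.** The most likely failures are conjugate addition of the liberated amine or of the silylamide to the ynone during warming or quench, and incomplete acylation by the hindered acetylide. Fallback: from 5, the same lithium acetylide is added to isobutyraldehyde (THF, −78 °C) to give racemic 1-(2-bromo-4,6-dimethoxyphenyl)-4-methylpent-1-yn-3-ol F4, and the propargylic alcohol is oxidised with MnO2 (CH2Cl2, rt). This returns to the route at 8.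

## Further compounds

F0 | step 5 | none | none
F1 | step 6 | 4,5,7-trimethoxy-1,1-dimethyl-1,2-dihydronaphthalen-2-ol (racemic) | COC1=CC(O)C(C)(C)c2cc(OC)cc(OC)c21
F2 | step 6 | 1-(6-hydroxy-1,3,8-trimethoxy-5,5-dimethyl-5,6-dihydronaphthalen-2-yl)ethan-1-one (racemic) | COC1=CC(O)C(C)(C)c2cc(OC)c(C(C)=O)c(OC)c21
F3 | step 8 | 7-acetyl-2-[(dimethylamino)methyl]-3,6,8-trihydroxy-4,4-dimethylnaphthalen-1(4H)-one | CC(=O)c1c(O)cc2c(c1O)C(=O)C(CN(C)C)=C(O)C2(C)C
F4 | step 3 | 1-(2-bromo-4,6-dimethoxyphenyl)-4-methylpent-1-yn-3-ol (racemic) | CC(C)C(O)C#Cc1c(Br)cc(OC)cc1OC
A1 | alternative 1 | dimethyl 2,4-bis[2-(4-acetyl-3,5-dimethoxyphenyl)-2-methylpropanoyl]pentanedioate (mixture of stereoisomers) | COC(=O)C(CC(C(=O)OC)C(=O)C(C)(C)c1cc(OC)c(C(C)=O)c(OC)c1)C(=O)C(C)(C)c1cc(OC)c(C(C)=O)c(OC)c1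
A2 | alternative 1 | 2,2'-methylenebis(7-acetyl-3-hydroxy-6,8-dimethoxy-4,4-dimethylnaphthalen-1(4H)-one) | CC(=O)c1c(OC)cc2c(c1OC)C(=O)C(CC1=C(O)C(C)(C)c3cc(OC)c(C(C)=O)c(OC)c3C1=O)=C(O)C2(C)C
A3 | alternative 2 | 3-(2-diazoacetyl)-5-methoxy-4,4-dimethylcyclohexa-2,5-dien-1-one | COC1=CC(=O)C=C(C(=O)C=[N+]=[N-])C1(C)C
A4 | alternative 2 | triisopropyl{[(2-methyl-1,3-dioxolan-2-yl)ethynyl]oxy}silane | CC1(C#CO[Si](C(C)C)(C(C)C)C(C)C)OCCO1
A5 | alternative 2 | 8-hydroxy-3-methoxy-4,4-dimethyl-7-(2-methyl-1,3-dioxolan-2-yl)-6-(triisopropylsilyloxy)naphthalen-1(4H)-one | COC1=CC(=O)c2c(O)c(C3(C)OCCO3)c(O[Si](C(C)C)(C(C)C)C(C)C)cc2C1(C)C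
A6 | alternative 3 | 3,5-dimethoxy-8,8-dimethylbicyclo[4.2.0]octa-1,3,5-trien-7-one | COc1cc(OC)c2c(c1)C(C)(C)C2=O
A7 | alternative 3 | ethoxyethyne | CCOC#C
A8 | alternative 3 | 3-ethoxy-6,8-dimethoxy-4,4-dimethylnaphthalen-1(4H)-one | CCOC1=CC(=O)c2c(OC)cc(OC)cc2C1(C)C
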